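All runs stem from a simulated flask for an exercise; scatter was added.

**Watch first.** Follow the free monomer left, not the chains made, and take its logarithm once the feed has ended.

| flask | free monomer | initiator | temperature | remark | time |
|---|---|---|---|---|---|
| north | 0.20 M (fed, over 80 s) | 0.21 mM | −5 °C | run made earlier; the fed solution adds 0.25 times the starting volume |  |
| south-west | 0.20 M (fed, over 80 s) | 0.70 mM | 30 °C | run made earlier; the fed solution adds 0.25 times the starting volume |  |
| north-west | 0.20 M (fed, over 80 s) | 2.6 mM | −5 °C | run made earlier; the fed solution adds 0.25 times the starting volume |  |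
| south | 0.086 M (fed, over 80 s) | 0.78 mM | 30 °C | run made earlier; the fed solution adds 0.25 times the starting volume |  |
| Sunday's | 0.060 M (fed, over 80 s) | 0.78 mM | 60 °C | the fed solution adds 0.25 times the starting volume | 6.0 min |
| Saturday's | 0.20 M (fed, over 80 s) | 0.50 mM | 0 °C | the fed solution adds 0.25 times the starting volume | 6.0 min |
| Monday's | 0.050 M (fed, over 80 s) | 0.20 mM | 50 °C | the fed solution adds 0.25 times the starting volume | 6.0 min |
| Thursday's | 0.20 M (fed, over 80 s) | 2.5 mM | 5 °C | the fed solution adds 0.25 times the starting volume | 6.0 min |
| Tuesday's | 0.20 M (fed, over 80 s) | 0.78 mM | 20 °C | the fed solution adds 0.25 times the starting volume | 6.0 min |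

| run | time / min | monomer in chains / % |
|---|---|---|
| north | 1.00 | 0 |
| north | 2.50 | 2.9 |
| north | 5.00 | 13.1 |
| north | 6.00 | 18.5 |
| north | 15.0 | 59.7 |
| south-west | 0.500 | 3.8 |
| south-west | 1.00 | 23.8 |
| south-west | 1.50 | 46.8 |
| south-west | 2.00 | 58.1 |
| south-west | 2.50 | 64.2 |
| north-west | 3.00 | 40.2 |
| north-west | 5.00 | 74.6 |
| north-west | 8.00 | 93.2 |
| north-west | 10.0 | 96.9 |
| north-west | 15.0 | 99.4 |
| south | 0.500 | 2.5 |
| south | 1.00 | 15.3 |
| south | 1.50 | 35.9 |
| south | 2.00 | 49.6 |
| south | 2.50 | 57.3 |

(each reading ± 0.3 percentage points)

- charges are per starting volume, the dose included; the dosed solution carries all of it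
- the numbers in the tables scatter by 0.3 percentage points (one standard deviation)
- percentages count the whole charge, also what has not yet gone in

- the flasks put in order of amount of monomer in chains, in percent of the free monomer charged, best first, at 6.0 min (Sunday's / Saturday's / Monday's / Thursday's / Tuesday's)
- the amount of monomer in chains, in percent of the free monomer charged of the flask you put first, at 6.0 min
- the amount of monomer in chains, in percent of the free monomer charged of the flask you put last, at 6.0 min

**Steady half-life.** The north-west run falls from 25.4 % left at 5.00 min to 6.80 % at 8.00 min. So h is 1.58 min: the time in which the free monomer left halves. Between 3.00 min and 5.00 min the same run reads 1.62 min. Over those spans the north-west fall is steady, or pseudo-first-order in free monomer.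

**Initiator.** The north run, with 0.21 mM of initiator, reads h = 8.86 min. Set against the north-west run, h shortens as initiator to the power 0.686.

**Temperature.** The south-west run reads 1.45 min between 1.50 min and 2.00 min. That power gives 3.88 min for its 0.70 mM at −5 °C. Thursday's, at 5 °C, stands 2/7 of the way from −5 °C to 30 °C. Spreading the ratio of those two h evenly over that span gives Thursday's an h of 1.19 min. Start Thursday's from the north-west's 59.8 % left at 3.00 min. You then reckon 10.4 % left at 6.0 min.

**Weak link.** The south-west fall is slowing: its next interval reads 2.20 min, longer than the last. One interval back by the same ratio, near the end of the feed, the south-west h is about 0.956 min. Thursday's h becomes 1.06 min, which leaves 8.37 %. Commit to 91.6 % in chains for Thursday's.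

**The forecast.** It says Thursday's > Tuesday's > Saturday's > Sunday's > Monday's, with 99 % first and 4.3 % last. Its ground is “chains that stay alive when cold but die when warm”. Its top stands higher than your reckoning.

**The flasks.** They give Thursday's > Tuesday's > Saturday's > Sunday's > Monday's, with 97.9 % first and 11.5 % last.

    living end → dead end A (k = 0.0280 s⁻¹, Ea = 88.0 kJ mol⁻¹)
    free monomer + initiator → living end + monomer in chains (k = 0.0680 L mol⁻¹ s⁻¹, Ea = 64.0 kJ mol⁻¹)
    free monomer + living end → monomer in chains + living end, rate k3*[living end]*[free monomer] (k = 160 L mol⁻¹ s⁻¹, Ea = 43.0 kJ mol⁻¹)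
    2 living end → dead end B (k = 4.20 L mol⁻¹ s⁻¹, Ea = 44.0 kJ mol⁻¹)
    (constants at 20 °C)

**Where they part.** At 1.88 min, Thursday's free monomer has a half-life by chain growth of 0.79 min, shorter than the 2.9 min of its living end by the step to dead end A. Thursday's keeps 2.1 % of its free monomer at 6.00 min, and its h from the end of the feed averages 0.889 min, shorter than your 1.06 min. Tuesday's gives 1.93 min over the same span, longer than Thursday's, while its living end falls from 9.15 × 10⁻⁵ M at 1.33 min to 1.16 × 10⁻⁵ M at 6.00 min.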